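**The vessel.** The closed, stirred vessel holds a racemate, partner and a little single-handed free catalyst. Sunday's and Saturday's differ in their catalyst charge.

the same everywhere: left-handed substrate 0.30 M; right-handed substrate 0.30 M

| charge | partner | free catalyst | remark | time |
|---|---|---|---|---|
| elm | 0.45 M | 3.4 mM | run made earlier |  |
| oak | 0.45 M | 8.9 mM | run made earlier |  |
| Sunday's | 0.450 M | 7.5 mM |  | 10 min |
| Saturday's | 0.450 M | 2.5 mM |  | 10 min |

| run | time / min | right-handed substrate / % | left-handed substrate / % |
|---|---|---|---|
| elm | 0.500 | 49.8 | 49.2 |
| elm | 1.50 | 49.7 | 49.2 |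
| elm | 3.00 | 49.6 | 48.4 |
| elm | 4.00 | 49.3 | 49.0 |
| elm | 6.00 | 48.7 | 48.6 |
| elm | 8.00 | 48.6 | 47.9 |
| elm | 10.0 | 48.9 | 47.8 |
| oak | 0.500 | 49.6 | 49.1 |
| oak | 1.50 | 49.6 | 48.2 |
| oak | 3.00 | 48.8 | 47.9 |
| oak | 4.00 | 48.6 | 47.4 |
| oak | 6.00 | 48.0 | 46.5 |
| oak | 8.00 | 47.2 | 46.4 |
| oak | 10.0 | 47.0 | 45.9 |

(scatter of a reading: 0.3 percentage points)

- free catalyst is single-handed; left-handed substrate and right-handed substrate are mirror images of each other, charged as a racemate, each of them at the stated concentration
- the analysis behind the earlier runs scatters by 0.3 percentage points, standard deviation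
- an excess is below zero if the other one leads

1. which of the two ends with the higher excess of right-handed substrate over left-handed substrate among what is left of the two ("neither" if they lie within 2 percentage points) (Sunday's / Saturday's / neither)
2. excess of right-handed substrate over left-handed substrate among what is left of the two at the end, Sunday's
3. excess of right-handed substrate over left-handed substrate among what is left of the two at the end, Saturday's

**Two amounts.** Taken over its readings, the oak run has an excess (enantiomeric excess) of 1.10%, and its catalyst share, catalyst over both substrates charged, is 1.48%. The elm run gives 0.657% on 0.567%.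

**The lean.** The reckoning here takes the excess as proportional to catalyst share and to partner charge; elm and oak both hold 0.45 M of partner, so the second assumption stays untested. Oak then gives the lean, 1.65 L mol⁻¹, the excess per catalyst share and per unit of partner concentration. Elm reads 2.58 L mol⁻¹, but its excess stands closer to the scatter, so oak's lean is kept. Oak's value is a mean over its readings; taking that mean to stand for the end, a further assumption, the lean gives 0.930% for Sunday's and 0.310% for Saturday's, which lie within the margin of each other.

**The forecast.** It says 1.2% (0.8% to 1.7%) for Sunday's, 0.55% (0.3% to 0.9%) for Saturday's, and neither: “The gap should scale roughly with catalyst, perhaps sublinearly.” Both values lie above this reckoning.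

**The result.** Sunday's ends at 0.813% and Saturday's at 0.339%, 0.47 percentage points apart and so within the margin, and the answer is neither, as forecast. At the end of Sunday's, left-handed product stands at 4.78% and right-handed product at 0.863%. Sunday's end value gives a lean of 1.44 L mol⁻¹, against the 1.65 L mol⁻¹ carried from oak's mean over its readings.

    partner + catalyst intermediate B → free catalyst + right-handed product (k = 2.70 L mol⁻¹ min⁻¹)
    partner → decomposed reagent (k = 0.130 min⁻¹)
    2 free catalyst ⇌ resting dimer, settled at all times (K = 110 L mol⁻¹)
    free catalyst + left-handed substrate ⇌ catalyst intermediate A (K = 1.90 L mol⁻¹, k = 1900 L mol⁻¹ min⁻¹)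
    left-handed substrate ⇌ right-handed substrate (k = 0.170 min⁻¹)
    partner + catalyst intermediate A → free catalyst + left-handed product (k = 7.30 L mol⁻¹ min⁻¹)
    free catalyst + right-handed substrate ⇌ catalyst intermediate B (K = 0.910 L mol⁻¹, k = 310 L mol⁻¹ min⁻¹)

**Second flask.** With 0.27 M of partner and otherwise as Sunday's, the lean gives 0.558%. That neighbour flask gives 0.487%.

(All runs were computed with constants of no real substance, and the scatter is random.)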